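## Retrosynthetic overview

1. The (E)-disubstituted alkene next to the ring is cut last (olefin cross-metathesis), giving a butenolide-bearing 1,4-diene and a 2-vinyl-tetrahydrofuran γ-lactone.
2. The γ-lactone is grown from an acetyl group on C5: enolate alkylation, then chelation-controlled MeMgBr addition and lactonisation set the lactone carbinol carbon.
3. The tetrahydrofuran is closed at C3–C4 by ring-closing metathesis of a bis-allylic ether, then hydrogenated. The enabling feature is that ring oxygen O1 sits between quaternary C2 and tertiary C5, while C3 and C4 are the only ring atoms without substituents or stereochemistry, so each can start as the inner carbon of a vinyl group.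
4. The ether is assembled by iridium-catalysed allylic etherification of a tertiary allylic alkoxide (from (S)-2-methylglycidol, which fixes C2) with an allylic phosphate (the catalyst fixes C5).
5. Ring order: tetrahydrofuran (step 6), γ-lactone (step 11), butenolide (step 19, on the side-chain fragment).

Key step: step 6

Remark: tetrahydrofuran atoms are numbered O1, C2 (quaternary), C3, C4, C5 throughout. The silyloxy-bearing carbon brought in with 5 is a disposable stereocentre (erased in step 9), drawn in the (S) series; either enantiomer of 5 should serve.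

Remark: compounds 26–30 are racemic; their stereocentre is destroyed in step 19.

Step 1
Reactants: 1 (S)-2-methylglycidol
Product: 2 (2R)-2-[(benzyloxy)methyl]-2-methyloxirane
Conditions: NaH, BnBr, Bu4NI (cat.), THF, 0 °C to rt
Reagents that add atoms: benzyl bromide, BrCc1ccccc1
Why: Williamson O-benzylation of the primary alkoxide; the quaternary epoxide carbon is not touched, and the descriptor changes from S to R only because the ranking of the two CH2 groups changes.

Step 2
Reactants: 2 (2R)-2-[(benzyloxy)methyl]-2-methyloxirane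
Product: 4 (2R)-1-(benzyloxy)-2-methylbut-3-en-2-ol, via sulfonium betaine 3 (not isolated)
Conditions: Me3SI (3 equiv), n-BuLi (3 equiv), THF, −10 °C to rt
Reagents that add atoms: trimethylsulfonium iodide, C[S+](C)C.[I-]
Why: One-carbon homologation of an epoxide to an allylic alcohol with dimethylsulfonium methylide: the ylide opens the epoxide at its CH2 terminus and the betaine loses dimethyl sulfide by ylide-mediated elimination, so the quaternary stereocentre is retained.

Step 3
Reactants: 5 (S)-but-3-en-2-ol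
Product: 6 tert-butyl[(2S)-but-3-en-2-yloxy]dimethylsilane
Conditions: TBSCl, imidazole, CH2Cl2, 0 °C to rt
Reagents that add atoms: tert-butyldimethylsilyl chloride, CC(C)(C)[Si](C)(C)Cl
Why: Standard silylation of a secondary alcohol; the stereocentre is not involved.

Step 4
Reactants: 6 tert-butyl[(2S)-but-3-en-2-yloxy]dimethylsilane; 7 diethyl allyl phosphate
Product: 8 (2E,4S)-4-[(tert-butyldimethylsilyl)oxy]pent-2-en-1-yl diethyl phosphate
Conditions: second-generation Grubbs catalyst (3 mol %), 7 (3 equiv), CH2Cl2, 40 °C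
Reagents that add atoms: none
Why: Olefin cross-metathesis of a slowly dimerising secondary allylic silyl ether with an unhindered allyl phosphate in excess; the E alkene is the thermodynamically favoured product.

Step 5
Reactants: 4 (2R)-1-(benzyloxy)-2-methylbut-3-en-2-ol; 8 (2E,4S)-4-[(tert-butyldimethylsilyl)oxy]pent-2-en-1-yl diethyl phosphate
Product: 10 (2R)-1-(benzyloxy)-2-methylbut-3-en-2-yl (3R,4S)-4-[(tert-butyldimethylsilyl)oxy]pent-1-en-3-yl ether, via copper alkoxide 9 (not isolated)
Conditions: 4, n-BuLi, THF, 0 °C; CuI; then 8 (1.2 equiv), [Ir(cod)Cl]2 (2.5 mol %), (Ra,Rc,Rc)-(1,1'-binaphthalene-2,2'-diyl) N,N-bis(1-phenylethyl)phosphoramidite (5 mol %), THF, rt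
Reagents that add atoms: none
Why: Iridium-catalysed asymmetric allylic etherification of an aliphatic copper alkoxide: the allyl–iridium intermediate is attacked at its substituted terminus to give the branched ether, the chiral phosphoramidite controls the face and should set C5 as R (the antipodal ligand would be used if the sense proved opposite), the phosphate leaving group releases no competing alkoxide, and C2 is carried through unchanged.

Step 6
Reactants: 10 (2R)-1-(benzyloxy)-2-methylbut-3-en-2-yl (3R,4S)-4-[(tert-butyldimethylsilyl)oxy]pent-1-en-3-yl ether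
Product: 11 (2R,5R)-2-[(benzyloxy)methyl]-5-{(1S)-1-[(tert-butyldimethylsilyl)oxy]ethyl}-2-methyl-2,5-dihydrofuran
Conditions: second-generation Grubbs catalyst (5 mol %), CH2Cl2 (0.01 M), 40 °C, argon sparge
Reagents that add atoms: none
Why: Ring-closing olefin metathesis: the ruthenium alkylidene should load on the less hindered vinyl group at C5, add across the vinyl group on C2 in an intramolecular [2+2] step and cyclorevert with loss of ethylene, so that C3=C4 is the ring-closing bond (reduced to C3–C4 in step 7). The closest known reaction type is the ring-closing metathesis of bis-allylic ethers obtained by metal-catalysed allylic etherification, which gives 2,5-dihydrofurans also when one ether carbon is fully substituted. The single ring closed is the five-membered oxacycle O1–C2–C3–C4–C5, formed from a 1,6-diene with the oxygen in the middle of the tether; the two substituents on C2 favour the folded conformer. No stereocentre is made: C2 (step 1) and C5 (step 5) are carried through untouched, and the trans relationship between the C2 benzyloxymethyl arm and the C5 side chain is simply inherited from 10. The step needs cyclisation to win over oligomerisation and over migration of the new double bond towards C5; high dilution, removal of ethylene and the absence of any other alkene in 10 secure the first, and hydride-free conditions with prompt work-up the second.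

Step 7
Reactants: 11 (2R,5R)-2-[(benzyloxy)methyl]-5-{(1S)-1-[(tert-butyldimethylsilyl)oxy]ethyl}-2-methyl-2,5-dihydrofuran
Product: 12 (2R,5R)-2-[(benzyloxy)methyl]-5-{(1S)-1-[(tert-butyldimethylsilyl)oxy]ethyl}-2-methyltetrahydrofuran
Conditions: H2 (1 atm), PtO2 (5 mol %), EtOAc, rt
Reagents that add atoms: none
Why: Heterogeneous hydrogenation of the cis ring alkene; PtO2 is chosen because it should neither move the double bond towards C5 nor cleave the benzyl or ring C–O bonds, and no stereocentre is touched.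

Step 8
Reactants: 12 (2R,5R)-2-[(benzyloxy)methyl]-5-{(1S)-1-[(tert-butyldimethylsilyl)oxy]ethyl}-2-methyltetrahydrofuran
Product: 13 (1S)-1-{(2R,5R)-5-[(benzyloxy)methyl]-5-methyltetrahydrofuran-2-yl}ethan-1-ol
Conditions: Bu4NF, THF, 0 °C to rt
Reagents that add atoms: none
Why: Fluoride cleavage of the silyl ether; the benzyl ether is stable.

Step 9
Reactants: 13 (1S)-1-{(2R,5R)-5-[(benzyloxy)methyl]-5-methyltetrahydrofuran-2-yl}ethan-1-ol
Product: 14 1-{(2R,5R)-5-[(benzyloxy)methyl]-5-methyltetrahydrofuran-2-yl}ethan-1-one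
Conditions: Dess–Martin periodinane, CH2Cl2, 0 °C to rt
Reagents that add atoms: none
Why: Dess–Martin oxidation of the secondary alcohol under mild, non-epimerising conditions; it removes the disposable stereocentre and leaves C5 intact.

Step 10
Reactants: 14 1-{(2R,5R)-5-[(benzyloxy)methyl]-5-methyltetrahydrofuran-2-yl}ethan-1-one
Product: 16 ethyl 4-{(2R,5R)-5-[(benzyloxy)methyl]-5-methyltetrahydrofuran-2-yl}-4-oxobutanoate, via lithium enolate 15 (not isolated)
Conditions: LiN(iPr)2 (1.05 equiv), THF, −78 °C; ethyl bromoacetate, DMPU, −78 °C to −30 °C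
Reagents that add atoms: ethyl bromoacetate, BrCC(=O)OCC
Why: Kinetic deprotonation with a hindered amide base should occur at the methyl group and not at the hindered, alkoxy-bearing C5 methine, and the enolate is C-alkylated by the bromoacetate (SN2) without epimerising C5 at low temperature.

Step 11
Reactants: 16 ethyl 4-{(2R,5R)-5-[(benzyloxy)methyl]-5-methyltetrahydrofuran-2-yl}-4-oxobutanoate
Product: 18 (5S)-5-{(2R,5R)-5-[(benzyloxy)methyl]-5-methyltetrahydrofuran-2-yl}-5-methyldihydrofuran-2(3H)-one, via hydroxy ester 17 (not isolated)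
Conditions: MeMgBr (1.2 equiv), CH2Cl2/Et2O, −78 °C to 0 °C; then TsOH·H2O (cat.), CH2Cl2, rt
Reagents that add atoms: methylmagnesium bromide, C[Mg]Br
Why: Chelation-controlled Grignard addition: magnesium bridges ring oxygen O1 and the ketone oxygen, methyl is delivered from the face of the C5 hydrogen, which should give the (S)-carbinol, and the γ-hydroxy ester lactonises with loss of ethanol; the ketone reacts faster than the ester at −78 °C.

Step 12
Reactants: 18 (5S)-5-{(2R,5R)-5-[(benzyloxy)methyl]-5-methyltetrahydrofuran-2-yl}-5-methyldihydrofuran-2(3H)-one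
Product: 19 (5S)-5-[(2R,5R)-5-(hydroxymethyl)-5-methyltetrahydrofuran-2-yl]-5-methyldihydrofuran-2(3H)-one
Conditions: H2 (1 atm), Pd(OH)2/C, EtOAc, rt
Reagents that add atoms: none
Why: Hydrogenolysis of the benzyl ether at a stage where the molecule holds no alkene; lactone and ring ether are inert.

Step 13
Reactants: 19 (5S)-5-[(2R,5R)-5-(hydroxymethyl)-5-methyltetrahydrofuran-2-yl]-5-methyldihydrofuran-2(3H)-one
Product: 20 (2R,5R)-2-methyl-5-[(2S)-2-methyl-5-oxotetrahydrofuran-2-yl]tetrahydrofuran-2-carbaldehyde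
Conditions: Dess–Martin periodinane, CH2Cl2, 0 °C to rt
Reagents that add atoms: none
Why: Dess–Martin oxidation of the primary alcohol to an aldehyde that has no α-hydrogen and so cannot epimerise.

Step 14
Reactants: 20 (2R,5R)-2-methyl-5-[(2S)-2-methyl-5-oxotetrahydrofuran-2-yl]tetrahydrofuran-2-carbaldehyde
Product: 21 (5S)-5-[(2R,5R)-5-ethenyl-5-methyltetrahydrofuran-2-yl]-5-methyldihydrofuran-2(3H)-one
Conditions: Ph3PCH3Br, KOtBu, THF, 0 °C; then 20, −78 °C to 0 °C
Reagents that add atoms: methyltriphenylphosphonium bromide, C[P+](c1ccccc1)(c1ccccc1)c1ccccc1.[Br-]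
Why: Wittig methylenation; the aldehyde reacts far faster than the lactone with a slight excess of ylide at low temperature.

Step 15
Reactants: 22 pent-1-en-4-yne
Product: 24 (3E)-4-methylhepta-3,6-dien-1-ol, via alkenylalane 23 (not isolated)
Conditions: Me3Al (2 equiv), Cp2ZrCl2 (0.25 equiv), CH2Cl2, 0 °C to rt; then n-BuLi, hexane/THF, −78 °C; ethylene oxide, −78 °C to rt; aq. HCl
Reagents that add atoms: trimethylaluminium, C[Al](C)C; ethylene oxide, C1CO1
Why: Zirconium-catalysed syn-methylalumination of the terminal alkyne (the isolated alkene is not carbometallated under these conditions) fixes the E trisubstituted alkene, and the derived ate complex opens ethylene oxide with retention of alkene geometry.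

Step 16
Reactants: 24 (3E)-4-methylhepta-3,6-dien-1-ol
Product: 25 (4E)-7-iodo-4-methylhepta-1,4-diene
Conditions: I2, PPh3, imidazole, CH2Cl2, 0 °C
Reagents that add atoms: iodine, [I][I]
Why: Appel-type iodination of a primary alcohol (SN2 on the alkoxyphosphonium salt); the alkenes are not affected.

Step 17
Reactants: 26 3-bromodihydrofuran-2(3H)-one
Product: 27 3-(phenylsulfanyl)dihydrofuran-2(3H)-one
Conditions: PhSH, Et3N, CH2Cl2, 0 °C to rt
Reagents that add atoms: thiophenol, Sc1ccccc1
Why: SN2 displacement of an α-bromo lactone by a thiolate.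

Step 18
Reactants: 27 3-(phenylsulfanyl)dihydrofuran-2(3H)-one; 25 (4E)-7-iodo-4-methylhepta-1,4-diene
Product: 29 3-[(3E)-4-methylhepta-3,6-dien-1-yl]-3-(phenylsulfanyl)dihydrofuran-2(3H)-one, via sodium enolate 28 (not isolated)
Conditions: NaN(SiMe3)2, THF, −78 °C; then 25, DMPU, −78 °C to rt
Reagents that add atoms: none
Why: C-alkylation of the sulfur-stabilised lactone enolate by a primary iodide (SN2), the standard entry to 3-alkyl butenolides.

Step 19
Reactants: 29 3-[(3E)-4-methylhepta-3,6-dien-1-yl]-3-(phenylsulfanyl)dihydrofuran-2(3H)-one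
Product: 31 3-[(3E)-4-methylhepta-3,6-dien-1-yl]furan-2(5H)-one, via sulfoxide 30 (not isolated)
Conditions: mCPBA (1.0 equiv), CH2Cl2, −78 °C; then toluene, 110 °C
Reagents that add atoms: none
Why: Sulfide oxidation is much faster than alkene epoxidation at −78 °C, and thermal syn-elimination of the sulfoxide towards the ring CH2 should give the conjugated endocyclic butenolide.

Step 20
Reactants: 21 (5S)-5-[(2R,5R)-5-ethenyl-5-methyltetrahydrofuran-2-yl]-5-methyldihydrofuran-2(3H)-one; 31 3-[(3E)-4-methylhepta-3,6-dien-1-yl]furan-2(5H)-one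
Product: 32 (5S)-5-methyl-5-[(2R,5R)-5-methyl-5-{(1E,4E)-4-methyl-7-(2-oxo-2,5-dihydrofuran-3-yl)hepta-1,4-dien-1-yl}tetrahydrofuran-2-yl]dihydrofuran-2(3H)-one
Conditions: second-generation Hoveyda–Grubbs catalyst (10 mol %), 31 (3 equiv), CH2Cl2, 40 °C
Reagents that add atoms: none
Why: Olefin cross-metathesis between a vinyl group on a fully substituted carbon (does not homodimerise) and an unhindered terminal alkene in excess; the bulky C2 substituent should enforce the E alkene, and the trisubstituted alkene and the butenolide are too hindered or electron-poor to take part.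

## Compound list

1 | (S)-2-methylglycidol | OC[C@@]1(C)CO1 | starting material
2 | (2R)-2-[(benzyloxy)methyl]-2-methyloxirane | c1ccccc1COC[C@@]1(C)CO1 | intermediate
3 | (2R)-1-(benzyloxy)-4-(dimethylsulfonio)-2-methylbutan-2-olate (sulfonium betaine) | c1ccccc1COC[C@@]([O-])(C)CC[S+](C)C | intermediate
4 | (2R)-1-(benzyloxy)-2-methylbut-3-en-2-ol | c1ccccc1COC[C@@](O)(C)C=C | intermediate
5 | (S)-but-3-en-2-ol | C[C@H](O)C=C | starting material
6 | tert-butyl[(2S)-but-3-en-2-yloxy]dimethylsilane | C[C@H](O[Si](C)(C)C(C)(C)C)C=C | intermediate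
7 | diethyl allyl phosphate | C=CCOP(=O)(OCC)OCC | starting material
8 | (2E,4S)-4-[(tert-butyldimethylsilyl)oxy]pent-2-en-1-yl diethyl phosphate | C[C@H](O[Si](C)(C)C(C)(C)C)/C=C/COP(=O)(OCC)OCC | intermediate
9 | copper alkoxide of 4 | [Cu+].[O-][C@](C)(C=C)COCc1ccccc1 | intermediate
10 | (2R)-1-(benzyloxy)-2-methylbut-3-en-2-yl (3R,4S)-4-[(tert-butyldimethylsilyl)oxy]pent-1-en-3-yl ether | C=C[C@@H](O[C@](C)(C=C)COCc1ccccc1)[C@H](C)O[Si](C)(C)C(C)(C)C | intermediate
11 | (2R,5R)-2-[(benzyloxy)methyl]-5-{(1S)-1-[(tert-butyldimethylsilyl)oxy]ethyl}-2-methyl-2,5-dihydrofuran | c1ccccc1COC[C@@]1(C)C=C[C@H]([C@H](C)O[Si](C)(C)C(C)(C)C)O1 | intermediate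
12 | (2R,5R)-2-[(benzyloxy)methyl]-5-{(1S)-1-[(tert-butyldimethylsilyl)oxy]ethyl}-2-methyltetrahydrofuran | c1ccccc1COC[C@@]1(C)CC[C@H]([C@H](C)O[Si](C)(C)C(C)(C)C)O1 | intermediate
13 | (1S)-1-{(2R,5R)-5-[(benzyloxy)methyl]-5-methyltetrahydrofuran-2-yl}ethan-1-ol | c1ccccc1COC[C@@]1(C)CC[C@H]([C@H](C)O)O1 | intermediate
14 | 1-{(2R,5R)-5-[(benzyloxy)methyl]-5-methyltetrahydrofuran-2-yl}ethan-1-one | c1ccccc1COC[C@@]1(C)CC[C@H](C(C)=O)O1 | intermediate
15 | lithium enolate of 14 | c1ccccc1COC[C@@]1(C)CC[C@H](C([O-])=C)O1.[Li+] | intermediate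
16 | ethyl 4-{(2R,5R)-5-[(benzyloxy)methyl]-5-methyltetrahydrofuran-2-yl}-4-oxobutanoate | c1ccccc1COC[C@@]1(C)CC[C@H](C(=O)CCC(=O)OCC)O1 | intermediate
17 | ethyl (4S)-4-{(2R,5R)-5-[(benzyloxy)methyl]-5-methyltetrahydrofuran-2-yl}-4-hydroxypentanoate | c1ccccc1COC[C@@]1(C)CC[C@H]([C@@](C)(O)CCC(=O)OCC)O1 | intermediate
18 | (5S)-5-{(2R,5R)-5-[(benzyloxy)methyl]-5-methyltetrahydrofuran-2-yl}-5-methyldihydrofuran-2(3H)-one | c1ccccc1COC[C@@]1(C)CC[C@H]([C@]2(C)CCC(=O)O2)O1 | intermediate
19 | (5S)-5-[(2R,5R)-5-(hydroxymethyl)-5-methyltetrahydrofuran-2-yl]-5-methyldihydrofuran-2(3H)-one | OC[C@@]1(C)CC[C@H]([C@]2(C)CCC(=O)O2)O1 | intermediate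
20 | (2R,5R)-2-methyl-5-[(2S)-2-methyl-5-oxotetrahydrofuran-2-yl]tetrahydrofuran-2-carbaldehyde | O=C[C@@]1(C)CC[C@H]([C@]2(C)CCC(=O)O2)O1 | intermediate
21 | (5S)-5-[(2R,5R)-5-ethenyl-5-methyltetrahydrofuran-2-yl]-5-methyldihydrofuran-2(3H)-one | C=C[C@@]1(C)CC[C@H]([C@]2(C)CCC(=O)O2)O1 | intermediate
22 | pent-1-en-4-yne | C=CCC#C | starting material
23 | dimethyl[(1E)-2-methylpenta-1,4-dien-1-yl]alane | C=CC/C(C)=C/[Al](C)C | intermediate
24 | (3E)-4-methylhepta-3,6-dien-1-ol | C=CC/C(C)=C/CCO | intermediate
25 | (4E)-7-iodo-4-methylhepta-1,4-diene | C=CC/C(C)=C/CCI | intermediate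
26 | 3-bromodihydrofuran-2(3H)-one (racemic) | BrC1CCOC1=O | starting material
27 | 3-(phenylsulfanyl)dihydrofuran-2(3H)-one (racemic) | O=C1OCCC1Sc1ccccc1 | intermediate
28 | sodium enolate of 27 | [Na+].[O-]C1=C(Sc2ccccc2)CCO1 | intermediate
29 | 3-[(3E)-4-methylhepta-3,6-dien-1-yl]-3-(phenylsulfanyl)dihydrofuran-2(3H)-one (racemic) | C=CC/C(C)=C/CCC1(Sc2ccccc2)CCOC1=O | intermediate
30 | 3-[(3E)-4-methylhepta-3,6-dien-1-yl]-3-(phenylsulfinyl)dihydrofuran-2(3H)-one | C=CC/C(C)=C/CCC1(S(=O)c2ccccc2)CCOC1=O | intermediate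
31 | 3-[(3E)-4-methylhepta-3,6-dien-1-yl]furan-2(5H)-one | C=CC/C(C)=C/CCC1=CCOC1=O | intermediate
32 | (5S)-5-methyl-5-[(2R,5R)-5-methyl-5-{(1E,4E)-4-methyl-7-(2-oxo-2,5-dihydrofuran-3-yl)hepta-1,4-dien-1-yl}tetrahydrofuran-2-yl]dihydrofuran-2(3H)-one | C/C(=C\CCC1=CCOC1=O)C/C=C/[C@@]1(C)CC[C@H]([C@]2(C)CCC(=O)O2)O1 | target

## Step count and risks

Total step count: 20. Longest linear sequence: 13 steps (steps 1, 2, 5–14 and 20, from (S)-2-methylglycidol).

**Steps most likely to fail**

**Step 5 (allylic etherification).** The hindered tertiary alkoxide may attack the unsubstituted allyl terminus (linear ether) or fail to turn the catalyst over, and facial control may be eroded by mismatch with the neighbouring silyloxy centre.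

Fallback, setting out from 4 and returning at 10: 4 would be acylated with commercial (S)-2-[(tert-butyldimethylsilyl)oxy]propanoic acid (DCC, DMAP) to the ester (2R)-1-(benzyloxy)-2-methylbut-3-en-2-yl (2S)-2-[(tert-butyldimethylsilyl)oxy]propanoate F1. Reduction with iBu2AlH at −78 °C and acetylation of the aluminium hemiacetal in the same flask (Ac2O, pyridine, DMAP) would give the α-acetoxy ether F2. Ionisation with BF3·OEt2 in the presence of KBF3(CH=CH2) should then add the vinyl group to the oxocarbenium ion anti to the silyloxy group (Felkin–Anh, no chelation with a silyl ether). That is expected to give the same (R) centre and hence 10.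

**Step 20 (cross-metathesis).** The vinyl group on the fully substituted C2 may fail to enter the catalytic cycle, so that only the side-chain olefin dimerises, or the skipped diene may suffer double-bond migration.

Fallback, setting out from aldehyde 20 and returning at 32, with a Julia–Kocienski olefination in place of metathesis:
- Commercial 4-(tert-butyldimethylsilyloxy)but-1-yne would be taken through the methylalumination/ethylene oxide protocol of step 15 to (3E)-6-[(tert-butyldimethylsilyl)oxy]-4-methylhex-3-en-1-ol F3.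
- PPh3/CCl4 would give the chloride F4, and HCl in MeOH the chloro alcohol F5.
- Mitsunobu coupling with 1-phenyl-1H-tetrazole-5-thiol (PPh3, DIAD) would give the sulfide F6, and (NH4)6Mo7O24/H2O2 the sulfone F7.
- Deprotonation of F7 with KN(SiMe3)2 in the presence of 20 (DME, −60 °C) should give the (E)-configured chlorodiene F8.
- Alkylation of enolate 28 with F8 (NaI, DMPU) would give the phenylsulfanyl lactone F9.
- Oxidation and thermolysis as in step 19, via the sulfoxide F10, returns to 32.

The sulfone is made before the phenylsulfanyl group is introduced, so the two sulfur oxidations do not interfere.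

**Step 10 (kinetic alkylation).** Enolate equilibration may lead to deprotonation at C5 (epimerisation, regioisomeric alkylation) and to over-alkylation.

Fallback, setting out from 14 and returning at 16: condensation of 14 with Me2NNH2 would give the N,N-dimethylhydrazone F11. Its azaenolate (LiN(iPr)2, THF, −78 °C to 0 °C), which forms at the less substituted carbon, would be alkylated with ethyl bromoacetate to the hydrazone F12. Mild hydrolysis (aq. CuCl2, THF) returns to 16.

Further compounds
F1 | step 5 | (2R)-1-(benzyloxy)-2-methylbut-3-en-2-yl (2S)-2-[(tert-butyldimethylsilyl)oxy]propanoate | C[C@H](O[Si](C)(C)C(C)(C)C)C(=O)O[C@](C)(C=C)COCc1ccccc1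
F2 | step 5 | (2S)-1-{[(2R)-1-(benzyloxy)-2-methylbut-3-en-2-yl]oxy}-2-[(tert-butyldimethylsilyl)oxy]propyl acetate (both acetal epimers) | C[C@H](O[Si](C)(C)C(C)(C)C)C(OC(C)=O)O[C@](C)(C=C)COCc1ccccc1
F3 | step 20 | (3E)-6-[(tert-butyldimethylsilyl)oxy]-4-methylhex-3-en-1-ol | OCC/C=C(\C)CCO[Si](C)(C)C(C)(C)C
F4 | step 20 | tert-butyl{[(3E)-6-chloro-3-methylhex-3-en-1-yl]oxy}dimethylsilane | ClCC/C=C(\C)CCO[Si](C)(C)C(C)(C)C
F5 | step 20 | (3E)-6-chloro-3-methylhex-3-en-1-ol | ClCC/C=C(\C)CCO
F6 | step 20 | 5-{[(3E)-6-chloro-3-methylhex-3-en-1-yl]sulfanyl}-1-phenyl-1H-tetrazole | ClCC/C=C(\C)CCSc1nnnn1-c1ccccc1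
F7 | step 20 | 5-{[(3E)-6-chloro-3-methylhex-3-en-1-yl]sulfonyl}-1-phenyl-1H-tetrazole | ClCC/C=C(\C)CCS(=O)(=O)c1nnnn1-c1ccccc1
F8 | step 20 | (5S)-5-{(2R,5R)-5-[(1E,4E)-7-chloro-4-methylhepta-1,4-dien-1-yl]-5-methyltetrahydrofuran-2-yl}-5-methyldihydrofuran-2(3H)-one | C/C(=C\CCCl)C/C=C/[C@@]1(C)CC[C@H]([C@]2(C)CCC(=O)O2)O1
F9 | step 20 | (5S)-5-methyl-5-[(2R,5R)-5-methyl-5-{(1E,4E)-4-methyl-7-[2-oxo-3-(phenylsulfanyl)tetrahydrofuran-3-yl]hepta-1,4-dien-1-yl}tetrahydrofuran-2-yl]dihydrofuran-2(3H)-one | C/C(=C\CCC1(Sc2ccccc2)CCOC1=O)C/C=C/[C@@]1(C)CC[C@H]([C@]2(C)CCC(=O)O2)O1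
F10 | step 20 | sulfoxide of F9 | C/C(=C\CCC1(S(=O)c2ccccc2)CCOC1=O)C/C=C/[C@@]1(C)CC[C@H]([C@]2(C)CCC(=O)O2)O1
F11 | step 10 | N,N-dimethylhydrazone of 14 | c1ccccc1COC[C@@]1(C)CC[C@H](C(C)=NN(C)C)O1
F12 | step 10 | ethyl 4-{(2R,5R)-5-[(benzyloxy)methyl]-5-methyltetrahydrofuran-2-yl}-4-(2,2-dimethylhydrazinylidene)butanoate | c1ccccc1COC[C@@]1(C)CC[C@H](C(CCC(=O)OCC)=NN(C)C)O1
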